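## Analysis of the target

The target 27 is a C2-symmetric, 20-membered macrodiolide, the head-to-tail dimer of a C10 hydroxy acid. Each half is numbered here as that acid: C1 is the lactone carbonyl, C2(Me)=C3 and C4=C5 the diene, C6 and C7 the methylenes, C8 the methyl-bearing and C9 the acyloxy-bearing stereocentre, and C10 the methylene carrying the oxazol-5-yl ring; the second half is primed. Only two stereocentres are independent, C8 and C9, both R and syn in the extended chain; the C2 axis repeats them, and the two pairs are too far apart for any relay between the halves. Each half contains a (2Z,4Z)-2-methylpenta-2,4-dienoate, an angelate-type ester whose C2=C3 bond is the disfavoured isomer and isomerises when the carboxyl is activated or a nucleophile adds reversibly at C3 or C5. The oxazoles are unsubstituted at their C2, so they bring an acidic C–H, a ring that opens on metalation there, and a basic nitrogen. The difficulty is to close a 20-membered ring and keep four Z olefins without ever activating a (2Z)-dienoic acid. The feature that invites the chosen move is the C(sp2)–C(sp3) junction C5–C6 (ring bonds C6–C7 and C16–C17 of the 1,11-dioxacycloicosane): it separates the planar dienoate from the stereogenic segment, it occurs twice in symmetry-related positions, and C6–C7 is exactly what a terminal vinyl group becomes on hydroboration.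

## Retrosynthetic reasoning

**27 to 25.** The ring bond C5′–C6′ is cut. This opens the macrocycle to the open-chain diester 25, which already holds both ester bonds, all four Z olefins and all four stereocentres, with a vinyl group at one end and a (Z)-alkenyl iodide at the other. Forward, the vinyl group is hydroborated to the alkylborane 26 and an intramolecular palladium-catalysed sp3–sp2 coupling closes the ring. The cut is made here and not at a lactone C–O bond because no acyl group is then activated after the dienes exist.

**25 to 23 and 19.** C2′=C3′ is cut. Forward, a Z-selective phosphonate olefination of the phosphonate terminus of 23 (through carbanion 24) with (2Z)-3-iodoprop-2-enal 19 builds the second dienoate on the finished ester and delivers the Z iodide that the ring closure needs.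

**23 to 16 and 21.** The symmetry-related bond C5–C6 is cut. Forward, the vinyl group of the phosphonate ester 16 is hydroborated to 22 and coupled with the alkenyl iodide 21. The two C5–C6 bonds are thus made by the same reaction type but one at a time, which leaves each coupling a single constitutional outcome. Both partners come from one alcohol, 13.

**21 to 16 and 19.** C2=C3 is cut. Forward, the same Z-selective olefination (through carbanion 20) converts 16 into the iododienoate 21.

**16 to 13 and 14.** The ester C1–O bond is cut at a stage where the acyl part is saturated at C2, so no geometry is at risk. Forward, acyl transfer from the ethyl phosphonopropanoate 14 to the secondary alcohol 13 goes through the ketene 15. Aldehyde 19 comes from the ester 17 by partial reduction through 18.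

**13 to 9 and 10.** The bond between C10 and oxazole C5 is cut. Forward, the C2-silylated oxazole 10 is metalated at C5 to 11 and opens the terminal epoxide 9 at its CH2 carbon to 12; the silyl group is then removed. The oxazole is brought in intact and the C9 carbinol arises without touching its configuration.

**9 to 7 to 6.** The epoxide comes from the 1,2-diol 7 by activation of the primary hydroxyl only (through 8). Diol 7 comes from the silyl ether 6.

**6 to 1 and 2.** The C8–C9 bond is cut. Forward, one reagent-controlled crotylboration of aldehyde 2 with the borane 4, made from 1 through 3, sets both stereocentres (borinate 5 is oxidised to 6). The Z geometry of 1 becomes the syn relationship, and the vinyl group left behind is the C6=C7 handle for both couplings.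

## Alternatives that were turned down

Alternative 1: (the textbook one)
- Disconnection: both lactone C1–O bonds.
- Forward key step: Yamaguchi-type cyclodimerisation, or esterification then macrolactonisation, of the seco acid A1, (2Z,4Z,8R,9R)-9-hydroxy-2,8-dimethyl-10-(1,3-oxazol-5-yl)deca-2,4-dienoic acid.
- Turned down because both ring-forming events activate the carboxyl of an angelate-type (2Z)-dienoic acid. The activated acyl species is a strong acceptor at C3 and C5, and reversible addition of the acyl-transfer catalyst or of carboxylate lets C2=C3 relax to 2E. This would happen twice, at the end, on the most valuable material. The step also forms no C–C bond, so the whole chain of A1 must be finished and carried through hydroxyl and carboxyl protection first.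

Alternative 2:
- Disconnection: the diene σ-bonds C3–C4 and C3′–C4′.
- Forward key step: double Stille coupling (palladium-catalysed head-to-tail cyclodimerisation) of the iodoacrylate/alkenylstannane monomer A2.
- Turned down on step economy and reagents. The vinyl group from the crotylation would have to be homologated by two carbons and turned into a (Z)-alkenylstannane, about five more steps on the longest line. The acyl part would come from (2Z)-3-iodo-2-methylprop-2-enoic acid A3, whose esterification again activates a Z acid open to addition–elimination at C3. Stoichiometric tin would be used beside two basic oxazoles, and a monomer with both reactive ends can close onto itself or grow into chains.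

Alternative 3:
- Disconnection: C4=C5 and C4′=C5′.
- Forward key step: ring-closing alkyne metathesis cyclodimerisation of the diyne ester A4 to the bis-enyne macrocycle A5, then double Z-selective semi-reduction.
- Turned down because A4 has two different alkynes (one conjugated, one alkyl-substituted) and metathesis is reversible and not orienting. Head-to-head and tail-to-tail unions are as accessible as head-to-tail, so A5 would be one of several 20-membered constitutional isomers. The Lewis-acidic alkylidyne would have to tolerate two oxazoles. The route would end with a semi-reduction of two conjugated enynes on the final ring, with over-reduction as a risk, and the longest line grows by at least four steps.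

Key step: step 10

Assumption: 1, 2, 10, 14 and 17 are purchased; 14 is used as the racemate, which is without consequence because its stereocentre becomes the sp2 carbon C2 (or C2′) in steps 7 and 9.

## Route

Step 1
Reactants: 1 cis-2-butene; 2 (tert-butyldimethylsilyloxy)acetaldehyde
Product: 6 (2S,3R)-1-[(tert-butyldimethylsilyl)oxy]-3-methylpent-4-en-2-ol, via (Z)-crotylpotassium 3 (not isolated), via (Z)-crotyldiisopinocampheylborane 4 (not isolated), via borinate ester 5 (not isolated)
Conditions: 1 (excess), KOt-Bu, n-BuLi, THF, −78 to −45 °C; (−)-Ipc2BOMe, −78 °C; BF3·OEt2, then 2, −78 °C; 3 M NaOH, 30% H2O2, rt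
Reagents that add atoms: none
Why: Brown (Z)-crotylboration through a closed chair transition state, so the Z geometry of 4 becomes the syn relationship of the new stereocentres. The isopinocampheyl groups derived from (+)-α-pinene direct the crotyl group to the Si face of 2, which should set C9 and C8 of the target (both R) in one event.

Step 2
Reactants: 6
Product: 7 (2S,3R)-3-methylpent-4-ene-1,2-diol
Conditions: Bu4NF, THF, 0 °C to rt
Reagents that add atoms: none
Why: Fluoride cleavage of the primary silyl ether; neither stereocentre nor the alkene is affected.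

Step 3
Reactants: 7
Product: 9 (2S)-2-[(2R)-but-3-en-2-yl]oxirane, via sodium alkoxide of the primary tosylate 8 (not isolated)
Conditions: NaH (2.2 equiv), N-tosylimidazole (1.05 equiv), THF, 0 °C to rt; volatile product kept as a concentrated ethereal solution
Reagents that add atoms: none
Why: One-pot selective sulfonylation of the primary hydroxyl and intramolecular Williamson closure (3-exo-tet). The C–O bond at the stereocentre is not broken, so its configuration is retained.

Step 4
Reactants: 9; 10 2-(triisopropylsilyl)-1,3-oxazole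
Product: 13 (2R,3R)-3-methyl-1-(1,3-oxazol-5-yl)pent-4-en-2-ol, via 5-lithio-2-(triisopropylsilyl)oxazole 11 (not isolated), via C2-silylated alcohol 12 (not isolated)
Conditions: 10, n-BuLi, THF, −78 °C; 9, BF3·OEt2, −78 °C; then 1 M HCl, THF, rt
Reagents that add atoms: none
Why: With C2 blocked by silicon, deprotonation occurs at C5 without ring opening to the isocyanide enolate. BF3-assisted SN2 opening of the terminal epoxide at its CH2 carbon forms the C10–oxazole bond. The acidic work-up protodesilylates the labile C2–Si bond.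

Step 5
Reactants: 13; 14 ethyl 2-[bis(2,2,2-trifluoroethoxy)phosphoryl]propanoate (racemic)
Product: 16 (2R,3R)-3-methyl-1-(1,3-oxazol-5-yl)pent-4-en-2-yl 2-[bis(2,2,2-trifluoroethoxy)phosphoryl]propanoate, via phosphonoketene 15 (not isolated)
Conditions: 14 (3 equiv), DMAP (0.3 equiv), toluene, reflux, 4 Å molecular sieves to remove EtOH
Reagents that add atoms: none
Why: DMAP-catalysed transesterification of a phosphonoacetate-type ester: the acidic α-C–H allows elimination of ethanol to ketene 15, which the secondary alcohol captures. The ester bond is made while C2 is still sp3, so no olefin geometry can be lost; 16 is an inconsequential mixture of epimers at the phosphonate carbon.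

Step 6
Reactants: 17 ethyl (2Z)-3-iodoprop-2-enoate
Product: 19 (2Z)-3-iodoprop-2-enal, via aluminium hemiacetal 18 (not isolated)
Conditions: i-Bu2AlH (1.05 equiv), CH2Cl2, −78 °C; MeOH, aq. KNa tartrate; dried solution used at once, cold and in the dark
Reagents that add atoms: none
Why: Partial reduction of an ester: the tetrahedral aluminium hemiacetal 18 is stable at −78 °C and releases the aldehyde only on work-up. The Z iodide is retained if the solution is used immediately.

Step 7
Reactants: 16; 19
Product: 21 (2R,3R)-3-methyl-1-(1,3-oxazol-5-yl)pent-4-en-2-yl (2Z,4Z)-5-iodo-2-methylpenta-2,4-dienoate, via potassium phosphonate carbanion 20 (not isolated)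
Conditions: 16, KN(SiMe3)2 (1.0 equiv), 18-crown-6 (4 equiv), THF, −78 °C; 19 (1.5 equiv), −78 °C
Reagents that add atoms: none
Why: Still–Gennari olefination: the electron-poor trifluoroethyl phosphonate and the crown-ether-separated potassium ion make collapse of the kinetic adduct faster than its reversal, which should give the (2Z)-trisubstituted enoate. One equivalent of base removes only the phosphonate α-proton (more acidic than the oxazole C2–H), and the 4Z iodide comes unchanged from 19.

Step 8
Reactants: 16; 21
Product: 23 (2R,3R)-3-methyl-1-(1,3-oxazol-5-yl)pent-4-en-2-yl (2Z,4Z,8R,9R)-9-({2-[bis(2,2,2-trifluoroethoxy)phosphoryl]propanoyl}oxy)-2,8-dimethyl-10-(1,3-oxazol-5-yl)deca-2,4-dienoate, via alkylborane of the phosphonate ester 22 (not isolated)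
Conditions: 16 (1.2 equiv), 9-BBN-H dimer (0.55 equiv), THF, 0 °C to rt; then 21 (1.0 equiv), Pd(dppf)Cl2 (0.05 equiv), AsPh3 (0.05 equiv), Cs2CO3 (3 equiv), DMF/THF/H2O, rt
Reagents that add atoms: none
Why: 9-BBN adds anti-Markovnikov to the monosubstituted vinyl group of 16 and gives the primary alkylborane 22; B–H is the limiting reagent, so none is left for the vinyl group of 21. Zerovalent palladium inserts into the C5–I bond of 21 with retention, the hydroxide-activated borane transfers its primary alkyl group and reductive elimination forms C5–C6 (B-alkyl Suzuki–Miyaura coupling). Under the carbonate the phosphonate should rest as its stabilised carbanion, which shields phosphorus from hydroxide, and it is reprotonated on work-up.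

Step 9
Reactants: 23; 19
Product: 25 (2R,3R)-3-methyl-1-(1,3-oxazol-5-yl)pent-4-en-2-yl (2Z,4Z,8R,9R)-9-{[(2Z,4Z)-5-iodo-2-methylpenta-2,4-dienoyl]oxy}-2,8-dimethyl-10-(1,3-oxazol-5-yl)deca-2,4-dienoate, via potassium carbanion 24 (not isolated)
Conditions: 23, KN(SiMe3)2 (1.0 equiv), 18-crown-6 (4 equiv), THF, −78 °C; 19 (1.5 equiv), −78 °C
Reagents that add atoms: none
Why: Still–Gennari olefination as in step 7, now on the phosphonate terminus of 23: fast collapse of the kinetic adduct should give the (2Z)-trisubstituted enoate, and the 4Z iodide comes unchanged from 19. One equivalent of base at −78 °C removes only the phosphonate α-proton, which is far more acidic than any proton of the existing dienoate or the oxazole C2–H.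

Step 10
Reactants: 25
Product: 27 (3Z,5Z,9R,10R,13Z,15Z,19R,20R)-3,9,13,19-tetramethyl-10,20-bis(1,3-oxazol-5-ylmethyl)-1,11-dioxacycloicosa-3,5,13,15-tetraene-2,12-dione (CNP0414419.1), via alkylborane of the open-chain diester 26 (not isolated)
Conditions: 9-BBN-H dimer (0.6 equiv), THF, 0 °C to rt; then syringe-pump addition (8 h) to Pd(dppf)Cl2 (0.2 equiv), AsPh3 (0.2 equiv), Cs2CO3 (3 equiv), degassed DMF/THF/H2O, rt, final 0.001 M
Reagents that add atoms: none
Why: 9-BBN adds anti-Markovnikov to the only monosubstituted alkene of 25, the C6′=C7′ vinyl group, far faster than to the ester-conjugated internal diene or the iodine-bearing diene, and gives the primary alkylborane 26 with boron on C6′. On slow addition to the catalyst, zerovalent palladium inserts into the C5′–I bond with retention, the hydroxide-activated borane transfers its primary alkyl group, and reductive elimination forms C5′–C6′ (intramolecular B-alkyl Suzuki–Miyaura coupling; closest known reaction type: macrocyclising B-alkyl Suzuki–Miyaura coupling of ω-borylalkyl (Z)-alkenyl iodides to large lactones). The 20-membered ring closes end-to-end through a 21-membered palladacycle; it is an unstrained macrocyclisation, for which the endo/exo distinction of small rings carries no weight. No stereocentre is formed: C8, C9, C8′ and C9′ are untouched, and the four Z olefins are carried over from 25 because oxidative addition, transmetalation and reductive elimination all proceed with retention at sp2 carbon. The step needs ring closure to outrun intermolecular coupling; 26 has exactly one nucleophilic and one electrophilic end, so the only competitor is chain growth, which high dilution and the turn elements of the chain (two Z,Z-dienes, two s-trans esters) should suppress. AsPh3 and the wide-bite-angle dppf ligand are chosen to speed transmetalation and reductive elimination relative to β-hydride elimination of the alkylpalladium intermediate and to Z/E scrambling of the dienylpalladium iodide. Both carboxyls are esters throughout, so no acyl group is activated at any point after the dienes exist.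

## Compound list

1 | cis-2-butene | C/C=C\C | starting material
2 | (tert-butyldimethylsilyloxy)acetaldehyde | O=CCO[Si](C)(C)C(C)(C)C | starting material
3 | (Z)-but-2-en-1-ylpotassium | C/C=C\[CH2-].[K+] | intermediate
4 | (Z)-but-2-en-1-yl-bis[(1R,2S,3R,5R)-isopinocampheyl]borane | C/C=C\CB([C@@H]1C[C@@H]2C[C@H]([C@H]1C)C2(C)C)[C@@H]1C[C@@H]2C[C@H]([C@H]1C)C2(C)C | intermediate
5 | diisopinocampheylborinate of 6 | C=C[C@@H](C)[C@@H](CO[Si](C)(C)C(C)(C)C)OB([C@@H]1C[C@@H]2C[C@H]([C@H]1C)C2(C)C)[C@@H]1C[C@@H]2C[C@H]([C@H]1C)C2(C)C | intermediate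
6 | (2S,3R)-1-[(tert-butyldimethylsilyl)oxy]-3-methylpent-4-en-2-ol | C=C[C@@H](C)[C@@H](CO[Si](C)(C)C(C)(C)C)O | intermediate
7 | (2S,3R)-3-methylpent-4-ene-1,2-diol | C=C[C@@H](C)[C@@H](CO)O | intermediate
8 | sodium (2S,3R)-3-methyl-1-(tosyloxy)pent-4-en-2-olate | C=C[C@@H](C)[C@@H](COS(=O)(=O)c1ccc(C)cc1)[O-].[Na+] | intermediate
9 | (2S)-2-[(2R)-but-3-en-2-yl]oxirane | C=C[C@@H](C)[C@H]1CO1 | intermediate
10 | 2-(triisopropylsilyl)-1,3-oxazole | CC(C)[Si](C(C)C)(C(C)C)c1ncco1 | starting material
11 | 5-lithio-2-(triisopropylsilyl)-1,3-oxazole | [Li]c1cnc(o1)[Si](C(C)C)(C(C)C)C(C)C | intermediate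
12 | (2R,3R)-3-methyl-1-[2-(triisopropylsilyl)-1,3-oxazol-5-yl]pent-4-en-2-ol | C=C[C@@H](C)[C@@H](Cc1cnc(o1)[Si](C(C)C)(C(C)C)C(C)C)O | intermediate
13 | (2R,3R)-3-methyl-1-(1,3-oxazol-5-yl)pent-4-en-2-ol | C=C[C@@H](C)[C@@H](Cc1cnco1)O | intermediate
14 | ethyl 2-[bis(2,2,2-trifluoroethoxy)phosphoryl]propanoate (racemic) | CCOC(=O)C(C)P(=O)(OCC(F)(F)F)OCC(F)(F)F | starting material
15 | 2-[bis(2,2,2-trifluoroethoxy)phosphoryl]prop-1-en-1-one | CC(=C=O)P(=O)(OCC(F)(F)F)OCC(F)(F)F | intermediate
16 | (2R,3R)-3-methyl-1-(1,3-oxazol-5-yl)pent-4-en-2-yl 2-[bis(2,2,2-trifluoroethoxy)phosphoryl]propanoate (epimers at the phosphonate carbon) | C=C[C@@H](C)[C@@H](Cc1cnco1)OC(=O)C(C)P(=O)(OCC(F)(F)F)OCC(F)(F)F | intermediate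
17 | ethyl (2Z)-3-iodoprop-2-enoate | CCOC(=O)/C=C\I | starting material
18 | diisobutylaluminium hemiacetal of 17 | CCOC(/C=C\I)O[Al](CC(C)C)CC(C)C | intermediate
19 | (2Z)-3-iodoprop-2-enal | O=C/C=C\I | intermediate
20 | potassium carbanion of 16 | C=C[C@@H](C)[C@@H](Cc1cnco1)OC(=O)[C-](C)P(=O)(OCC(F)(F)F)OCC(F)(F)F.[K+] | intermediate
21 | (2R,3R)-3-methyl-1-(1,3-oxazol-5-yl)pent-4-en-2-yl (2Z,4Z)-5-iodo-2-methylpenta-2,4-dienoate | C=C[C@@H](C)[C@@H](Cc1cnco1)OC(=O)/C(C)=C\C=C/I | intermediate
22 | (2R,3R)-5-(9-borabicyclo[3.3.1]nonan-9-yl)-3-methyl-1-(1,3-oxazol-5-yl)pentan-2-yl 2-[bis(2,2,2-trifluoroethoxy)phosphoryl]propanoate | B1(CC[C@@H](C)[C@@H](Cc2cnco2)OC(=O)C(C)P(=O)(OCC(F)(F)F)OCC(F)(F)F)C2CCCC1CCC2 | intermediate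
23 | (2R,3R)-3-methyl-1-(1,3-oxazol-5-yl)pent-4-en-2-yl (2Z,4Z,8R,9R)-9-({2-[bis(2,2,2-trifluoroethoxy)phosphoryl]propanoyl}oxy)-2,8-dimethyl-10-(1,3-oxazol-5-yl)deca-2,4-dienoate (open-chain diester with a vinyl terminus and a phosphonopropanoate terminus) | C=C[C@@H](C)[C@@H](Cc1cnco1)OC(=O)/C(C)=C\C=C/CC[C@@H](C)[C@@H](Cc1cnco1)OC(=O)C(C)P(=O)(OCC(F)(F)F)OCC(F)(F)F | intermediate
24 | potassium carbanion of 23 | C=C[C@@H](C)[C@@H](Cc1cnco1)OC(=O)/C(C)=C\C=C/CC[C@@H](C)[C@@H](Cc1cnco1)OC(=O)[C-](C)P(=O)(OCC(F)(F)F)OCC(F)(F)F.[K+] | intermediate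
25 | (2R,3R)-3-methyl-1-(1,3-oxazol-5-yl)pent-4-en-2-yl (2Z,4Z,8R,9R)-9-{[(2Z,4Z)-5-iodo-2-methylpenta-2,4-dienoyl]oxy}-2,8-dimethyl-10-(1,3-oxazol-5-yl)deca-2,4-dienoate (open-chain diester with a vinyl terminus and an iododienoate terminus) | C=C[C@@H](C)[C@@H](Cc1cnco1)OC(=O)/C(C)=C\C=C/CC[C@@H](C)[C@@H](Cc1cnco1)OC(=O)/C(C)=C\C=C/I | intermediate
26 | (2R,3R)-5-(9-borabicyclo[3.3.1]nonan-9-yl)-3-methyl-1-(1,3-oxazol-5-yl)pentan-2-yl (2Z,4Z,8R,9R)-9-{[(2Z,4Z)-5-iodo-2-methylpenta-2,4-dienoyl]oxy}-2,8-dimethyl-10-(1,3-oxazol-5-yl)deca-2,4-dienoate | B1(CC[C@@H](C)[C@@H](Cc2cnco2)OC(=O)/C(C)=C\C=C/CC[C@@H](C)[C@@H](Cc2cnco2)OC(=O)/C(C)=C\C=C/I)C2CCCC1CCC2 | intermediate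
27 | (3Z,5Z,9R,10R,13Z,15Z,19R,20R)-3,9,13,19-tetramethyl-10,20-bis(1,3-oxazol-5-ylmethyl)-1,11-dioxacycloicosa-3,5,13,15-tetraene-2,12-dione | C/C1=C/C=C\CC[C@@H](C)[C@@H](Cc2cnco2)OC(=O)/C(C)=C\C=C/CC[C@@H](C)[C@@H](Cc2cnco2)OC1=O | target

## Step count and least certain steps

Total step count: 10. Longest linear sequence: 9 steps (1, 2, 3, 4, 5, 7, 8, 9, 10); step 6 is a one-step side branch that supplies 19 to steps 7 and 9.

**Step 10 (key step).**
- Most likely to go wrong: chain growth competing with ring closure, because both pass through the same palladium intermediates and differ only in effective concentration. A second danger is Z to E scrambling at C4′=C5′, or β-hydride elimination, while the organopalladium species waits for a slow transmetalation at high dilution.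
- Fallback (sets out from 23, comes back to the route at 27): the ring is closed at C2′=C3′ by an olefination and not at C5′–C6′ by a coupling. Hydroboration of the vinyl group of 23 with 9-BBN would give the alkylborane F1. It would be coupled under the palladium conditions of step 8 with (2Z)-3-iodoprop-2-en-1-ol F2 (from 17 with i-Bu2AlH, 2.2 equiv, CH2Cl2, −78 to 0 °C) to the (Z)-allylic alcohol F3. Oxidation with MnO2 (CH2Cl2, rt) would give the (Z)-enal F4, used at once. Intramolecular Still–Gennari olefination through the potassium carbanion F5 (K2CO3, 18-crown-6, toluene, 0 °C, about 0.001 M) would then close the 20-membered ring to 27.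

**Step 8.**
- Most likely to go wrong: cleavage of a trifluoroethoxy group from phosphorus by the aqueous base of the coupling, or incomplete hydroboration because the oxazole and phosphoryl oxygens tie up the borane.
- Fallback (sets out from 13 and 21, comes back at 23): the phosphonate is attached only after the coupling. Alcohol 13 would be treated with 9-BBN, with B–H kept limiting; the hydroxyl is borylated with loss of H2 and the vinyl group hydroborated, giving the O,C-bis-boron derivative F6. Coupling with 21 under the same palladium conditions, in which the O–B bond is hydrolysed by the aqueous base, would give the hydroxy ester F7. Separately, 14 would be cleaved with Me3SnOH (1,2-dichloroethane, 80 °C; HCl work-up) to 2-[bis(2,2,2-trifluoroethoxy)phosphoryl]propanoic acid F8. Acylation of F7 with F8 (EDC·HCl, catalytic DMAP, CH2Cl2, 0 °C) gives 23; the acid activated here is saturated at C2, so no olefin geometry is at stake.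

**Step 9.**
- Most likely to go wrong: erosion of geometry, either by isomerisation of 19 before it is consumed or by incomplete Z selectivity at the trisubstituted olefin, on an advanced substrate where the isomers may be hard to separate.
- Fallback (sets out from 23, comes back at 25): the iodide is introduced after the olefination. The known reagent (2Z)-3-(tributylstannyl)prop-2-en-1-ol would be oxidised with MnO2 (CH2Cl2, rt) to (2Z)-3-(tributylstannyl)prop-2-enal F9, a more robust partner than 19. Still–Gennari olefination of carbanion 24 with F9 would give the (2Z,4Z)-5-stannyldienoate F10. Iododestannylation (I2, CH2Cl2, 0 °C) replaces tin by iodine with retention and gives 25.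

**Step 5.**
- Most likely to go wrong: attack of the alcohol at phosphorus with loss of trifluoroethoxide, or slow ketene formation from the α-methylated phosphonate, so that acyl transfer stalls at reflux.
- Fallback (sets out from 13, comes back at 21): the olefination reagent is built on the substrate. Acylation with bromoacetyl bromide and pyridine gives the bromoacetate F11. A Michaelis–Becker reaction with (PhO)2P(O)H and Et3N gives the (diphenoxyphosphoryl)acetate F12. C-Methylation (NaH, MeI) gives the 2-(diphenoxyphosphoryl)propanoate F13. Ando-type Z-selective olefination of its sodium carbanion F14 (NaH, THF, −78 °C) with 19 then gives 21 directly; part of F13 would be kept to serve in step 8 in place of 16.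

**Step 4.**
- Most likely to go wrong: Lewis-acid-induced rearrangement of the epoxide, or decomposition of the lithiated oxazole once BF3 is present, so that the opening does not go to completion.
- Fallback (sets out from 10 through 11, comes back at 12): the order of bond formation is reversed. Lithio-oxazole 11 would be allylated with allyl bromide to 5-(prop-2-en-1-yl)-2-(triisopropylsilyl)-1,3-oxazole F15. Lemieux–Johnson cleavage (catalytic OsO4, NaIO4, 2,6-lutidine, dioxane/H2O) gives [2-(triisopropylsilyl)-1,3-oxazol-5-yl]acetaldehyde F16, used crude. Brown crotylboration with 4 (Si-face attack as in step 1) gives the borinate F17 and, after oxidative work-up, 12, which is desilylated to 13 as in step 4. Steps 2 and 3 are then not needed.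

## Further compounds

F1 | step 10 | (2R,3R)-5-(9-borabicyclo[3.3.1]nonan-9-yl)-3-methyl-1-(1,3-oxazol-5-yl)pentan-2-yl (2Z,4Z,8R,9R)-9-({2-[bis(2,2,2-trifluoroethoxy)phosphoryl]propanoyl}oxy)-2,8-dimethyl-10-(1,3-oxazol-5-yl)deca-2,4-dienoate | B1(CC[C@@H](C)[C@@H](Cc2cnco2)OC(=O)/C(C)=C\C=C/CC[C@@H](C)[C@@H](Cc2cnco2)OC(=O)C(C)P(=O)(OCC(F)(F)F)OCC(F)(F)F)C2CCCC1CCC2
F2 | step 10 | (2Z)-3-iodoprop-2-en-1-ol | OC/C=C\I
F3 | step 10 | (2R,3R,6Z)-8-hydroxy-3-methyl-1-(1,3-oxazol-5-yl)oct-6-en-2-yl (2Z,4Z,8R,9R)-9-({2-[bis(2,2,2-trifluoroethoxy)phosphoryl]propanoyl}oxy)-2,8-dimethyl-10-(1,3-oxazol-5-yl)deca-2,4-dienoate | OC/C=C\CC[C@@H](C)[C@@H](Cc1cnco1)OC(=O)/C(C)=C\C=C/CC[C@@H](C)[C@@H](Cc1cnco1)OC(=O)C(C)P(=O)(OCC(F)(F)F)OCC(F)(F)F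
F4 | step 10 | (2R,3R,6Z)-3-methyl-1-(1,3-oxazol-5-yl)-8-oxooct-6-en-2-yl (2Z,4Z,8R,9R)-9-({2-[bis(2,2,2-trifluoroethoxy)phosphoryl]propanoyl}oxy)-2,8-dimethyl-10-(1,3-oxazol-5-yl)deca-2,4-dienoate | O=C/C=C\CC[C@@H](C)[C@@H](Cc1cnco1)OC(=O)/C(C)=C\C=C/CC[C@@H](C)[C@@H](Cc1cnco1)OC(=O)C(C)P(=O)(OCC(F)(F)F)OCC(F)(F)F
F5 | step 10 | potassium carbanion of F4 | O=C/C=C\CC[C@@H](C)[C@@H](Cc1cnco1)OC(=O)/C(C)=C\C=C/CC[C@@H](C)[C@@H](Cc1cnco1)OC(=O)[C-](C)P(=O)(OCC(F)(F)F)OCC(F)(F)F.[K+]
F6 | step 8 | 9-{[(2R,3R)-5-(9-borabicyclo[3.3.1]nonan-9-yl)-3-methyl-1-(1,3-oxazol-5-yl)pentan-2-yl]oxy}-9-borabicyclo[3.3.1]nonane | B1(CC[C@@H](C)[C@@H](Cc2cnco2)OB2C3CCCC2CCC3)C2CCCC1CCC2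
F7 | step 8 | (2R,3R)-3-methyl-1-(1,3-oxazol-5-yl)pent-4-en-2-yl (2Z,4Z,8R,9R)-9-hydroxy-2,8-dimethyl-10-(1,3-oxazol-5-yl)deca-2,4-dienoate | C=C[C@@H](C)[C@@H](Cc1cnco1)OC(=O)/C(C)=C\C=C/CC[C@@H](C)[C@@H](Cc1cnco1)O
F8 | step 8 | 2-[bis(2,2,2-trifluoroethoxy)phosphoryl]propanoic acid (racemic) | OC(=O)C(C)P(=O)(OCC(F)(F)F)OCC(F)(F)F
F9 | step 9 | (2Z)-3-(tributylstannyl)prop-2-enal | O=C/C=C\[Sn](CCCC)(CCCC)CCCC
F10 | step 9 | (2R,3R)-3-methyl-1-(1,3-oxazol-5-yl)pent-4-en-2-yl (2Z,4Z,8R,9R)-2,8-dimethyl-9-{[(2Z,4Z)-2-methyl-5-(tributylstannyl)penta-2,4-dienoyl]oxy}-10-(1,3-oxazol-5-yl)deca-2,4-dienoate | C=C[C@@H](C)[C@@H](Cc1cnco1)OC(=O)/C(C)=C\C=C/CC[C@@H](C)[C@@H](Cc1cnco1)OC(=O)/C(C)=C\C=C/[Sn](CCCC)(CCCC)CCCC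
F11 | step 5 | (2R,3R)-3-methyl-1-(1,3-oxazol-5-yl)pent-4-en-2-yl bromoacetate | C=C[C@@H](C)[C@@H](Cc1cnco1)OC(=O)CBr
F12 | step 5 | (2R,3R)-3-methyl-1-(1,3-oxazol-5-yl)pent-4-en-2-yl (diphenoxyphosphoryl)acetate | C=C[C@@H](C)[C@@H](Cc1cnco1)OC(=O)CP(=O)(Oc1ccccc1)Oc1ccccc1
F13 | step 5 | (2R,3R)-3-methyl-1-(1,3-oxazol-5-yl)pent-4-en-2-yl 2-(diphenoxyphosphoryl)propanoate | C=C[C@@H](C)[C@@H](Cc1cnco1)OC(=O)C(C)P(=O)(Oc1ccccc1)Oc1ccccc1
F14 | step 5 | sodium carbanion of F13 | C=C[C@@H](C)[C@@H](Cc1cnco1)OC(=O)[C-](C)P(=O)(Oc1ccccc1)Oc1ccccc1.[Na+]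
F15 | step 4 | 5-(prop-2-en-1-yl)-2-(triisopropylsilyl)-1,3-oxazole | C=CCc1cnc(o1)[Si](C(C)C)(C(C)C)C(C)C
F16 | step 4 | [2-(triisopropylsilyl)-1,3-oxazol-5-yl]acetaldehyde | O=CCc1cnc(o1)[Si](C(C)C)(C(C)C)C(C)C
F17 | step 4 | diisopinocampheylborinate of 12 | C=C[C@@H](C)[C@@H](Cc1cnc(o1)[Si](C(C)C)(C(C)C)C(C)C)OB([C@@H]1C[C@@H]2C[C@H]([C@H]1C)C2(C)C)[C@@H]1C[C@@H]2C[C@H]([C@H]1C)C2(C)C
A1 | alternative 1 | (2Z,4Z,8R,9R)-9-hydroxy-2,8-dimethyl-10-(1,3-oxazol-5-yl)deca-2,4-dienoic acid | OC(=O)/C(C)=C\C=C/CC[C@@H](C)[C@@H](Cc1cnco1)O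
A2 | alternative 2 | (2R,3R,6Z)-3-methyl-1-(1,3-oxazol-5-yl)-7-(tributylstannyl)hept-6-en-2-yl (2Z)-3-iodo-2-methylprop-2-enoate | CCCC[Sn](CCCC)(CCCC)/C=C\CC[C@@H](C)[C@@H](Cc1cnco1)OC(=O)/C(C)=C\I
A3 | alternative 2 | (2Z)-3-iodo-2-methylprop-2-enoic acid | OC(=O)/C(C)=C\I
A4 | alternative 3 | (2R,3R)-3-methyl-1-(1,3-oxazol-5-yl)oct-6-yn-2-yl (2Z)-2-methylhex-2-en-4-ynoate | CC#CCC[C@@H](C)[C@@H](Cc1cnco1)OC(=O)/C(C)=C\C#CC
A5 | alternative 3 | (3Z,9R,10R,13Z,19R,20R)-3,9,13,19-tetramethyl-10,20-bis(1,3-oxazol-5-ylmethyl)-1,11-dioxacycloicosa-3,13-diene-5,15-diyne-2,12-dione | C/C1=C/C#CCC[C@@H](C)[C@@H](Cc2cnco2)OC(=O)/C(C)=C\C#CCC[C@@H](C)[C@@H](Cc2cnco2)OC1=O
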